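**Retrosynthetic overview**

1. The ring A C2 phenol and both ring B phenols are unmasked last with BCl3 (one chelated methyl ether, two benzyl ethers). The acetate comes from a silyl ether, and the ester C(=O)–O bond is made by Mitsunobu inversion of an (S)-carbinol that carries ring B.
2. The ring A acid is assembled on 3,5-dimethoxybenzyne: the chain Grignard forms the C6–CH2 bond and carbon dioxide the C1–carboxyl bond in one flask. The feature used is the contiguous C2(oxygen)–C1(carboxyl)–C6(alkyl) array of ring A with the second oxygen at C4, which is the pattern left when a nucleophile adds to the far end of a 3-alkoxyaryne and the metalated carbon is then carboxylated.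
3. The chain Grignard comes from (R)-2-propyloxirane and a heptenyl Grignard (the acetate-bearing centre is taken from the chiral pool), followed by silylation, hydroboration, Appel bromination and magnesium insertion.
4. The ring B carbinol comes from (S)-2-propyloxirane and a hexenyl Grignard, then 9-BBN hydroboration and B-alkyl Suzuki–Miyaura coupling with 1,3-bis(benzyloxy)-5-bromobenzene.
5. No ring is formed; both benzene rings are bought. Order of events: chain, ring A acid (aryne), ester, protecting-group endgame.

Key step: step 7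

Assumption: both carbinol centres of the target read as (R) from the given structure, and all compounds marked as starting materials are taken to be commercially available.

**Route**

Step 1
Reactants: 1 1-bromo-3,5-dimethoxybenzene
Product: 2 1,2-dibromo-3,5-dimethoxybenzene
Conditions: NBS (1.0 equiv), MeCN, 0 °C → rt
Reagents that add atoms: N-bromosuccinimide, O=C1CCC(=O)N1Br
Why: Electrophilic aromatic bromination should go para to one methoxy group and ortho to the other, at the carbon next to the existing bromine, because the position between the two methoxy groups is the more hindered one.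

Step 2
Reactants: 3 (R)-2-propyloxirane; 4 7-bromohept-1-ene
Product: 6 (4R)-dodec-11-en-4-ol, via hept-6-en-1-ylmagnesium bromide 5 (not isolated)
Conditions: 4, Mg, THF, rt; then CuI (10 mol %), 3, THF, −30 → 0 °C; 1 M HCl quench
Reagents that add atoms: none
Why: Copper-catalysed Grignard opening of a terminal epoxide occurs by SN2 attack at the unsubstituted carbon, so the C–O stereocentre of the oxirane is untouched and the carbinol is (R).

Step 3
Reactants: 6 (4R)-dodec-11-en-4-ol
Product: 7 tert-butyl{[(4R)-dodec-11-en-4-yl]oxy}dimethylsilane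
Conditions: TBSCl, imidazole, DMF, rt
Reagents that add atoms: tert-butyldimethylsilyl chloride, CC(C)(C)[Si](C)(C)Cl
Why: Imidazole-promoted silylation of a secondary alcohol is routine and gives an ether that tolerates the borane, Appel and Grignard conditions ahead.

Step 4
Reactants: 7 tert-butyl{[(4R)-dodec-11-en-4-yl]oxy}dimethylsilane
Product: 9 (9R)-9-(tert-butyldimethylsilyloxy)dodecan-1-ol, via B-alkyl-9-BBN borane 8 (not isolated)
Conditions: 9-BBN, THF, 0 °C → rt; then 3 M NaOH, 30% H2O2, 0 °C → rt
Reagents that add atoms: hydrogen peroxide, OO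
Why: Anti-Markovnikov hydroboration of the terminal alkene with 9-BBN followed by oxidative work-up delivers the primary alcohol without affecting the silyl ether.

Step 5
Reactants: 9 (9R)-9-(tert-butyldimethylsilyloxy)dodecan-1-ol
Product: 10 {[(4R)-12-bromododecan-4-yl]oxy}(tert-butyl)dimethylsilane
Conditions: CBr4, PPh3, imidazole (buffer), CH2Cl2, 0 °C
Reagents that add atoms: tetrabromomethane, BrC(Br)(Br)Br
Why: The Appel reaction converts the primary alcohol into the bromide under near-neutral conditions that a secondary TBS ether withstands.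

Step 6
Reactants: 10 {[(4R)-12-bromododecan-4-yl]oxy}(tert-butyl)dimethylsilane
Product: 11 [(9R)-9-(tert-butyldimethylsilyloxy)dodecyl]magnesium bromide (THF solution, titrated and used directly)
Conditions: Mg turnings (activated with 1,2-dibromoethane), THF, rt → 40 °C
Reagents that add atoms: magnesium, [Mg]
Why: Oxidative insertion of magnesium into a primary alkyl bromide (Grignard formation) is reliable, and the remote silyl ether is inert to the reagent.

Step 7
Reactants: 2 1,2-dibromo-3,5-dimethoxybenzene; 11 [(9R)-9-(tert-butyldimethylsilyloxy)dodecyl]magnesium bromide; 12 carbon dioxide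
Product: 16 6-[(9R)-9-(tert-butyldimethylsilyloxy)dodecyl]-2,4-dimethoxybenzoic acid, via (2-bromo-4,6-dimethoxyphenyl)magnesium chloride 13 (not isolated), via 3,5-dimethoxybenzyne 14 (not isolated), via arylmagnesium bromide adduct 15 (not isolated)
Conditions: 2, i-PrMgCl·LiCl (1.05 equiv), THF, −20 °C; then 11 (1.5 equiv), −20 → 50 °C; then CO2 (dry gas), −20 °C → rt; brief cold 0.5 M HCl work-up
Reagents that add atoms: none
Why: Bromine–magnesium exchange at the bromine flanked by the methoxy group gives the ortho-bromoaryl Grignard 13, which on warming loses MgBrCl to release 3,5-dimethoxybenzyne 14 (exchange at the other bromine would lead to the same aryne). The primary alkyl Grignard 11 then adds across the strained triple bond (carbomagnesiation) at the aryne carbon remote from the flanking methoxy group, because that carbon is the less hindered and more electrophilic end of the inductively distorted aryne and the new aryl–magnesium bond is then placed next to the electron-withdrawing, chelating oxygen. The resulting 2,6-disubstituted arylmagnesium 15 is trapped by carbon dioxide at that carbon, so the aryl–CH2 bond (C6) and the aryl–carboxyl bond (C1) are formed in one flask. The closest known reaction type is the addition of alkyllithium and Grignard reagents to 3-methoxyarynes followed by electrophilic quench, the established entry to 6-alkylsalicylic acid ethers and 5-alkylresorcinol ethers. No ring is closed and no stereocentre is created, and the remote silyloxy centre of the chain is not touched. The selectivity needed is regiochemical (alkyl to C6, carboxyl to C1), secured by the C2 methoxy group beside the triple bond, and chemoselective capture of the aryne by 11 rather than by the hindered arylmagnesium species, secured by slow thermal release of the aryne into an excess of the more nucleophilic alkyl Grignard.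

Step 8
Reactants: 17 (S)-2-propyloxirane; 18 6-bromohex-1-ene
Product: 20 (4S)-undec-10-en-4-ol, via hex-5-en-1-ylmagnesium bromide 19 (not isolated)
Conditions: 18, Mg, THF, rt; then CuI (10 mol %), 17, THF, −30 → 0 °C; 1 M HCl quench
Reagents that add atoms: none
Why: The same copper-catalysed SN2 opening at the terminal epoxide carbon leaves the stereocentre intact and gives the (S)-carbinol needed for later inversion.

Step 9
Reactants: 21 5-bromobenzene-1,3-diol
Product: 22 1,3-bis(benzyloxy)-5-bromobenzene
Conditions: BnBr (2.2 equiv), K2CO3, DMF, rt → 60 °C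
Reagents that add atoms: benzyl bromide, BrCc1ccccc1
Why: Williamson etherification of both phenols is straightforward and gives ethers that BCl3 removes at the end.

Step 10
Reactants: 20 (4S)-undec-10-en-4-ol; 22 1,3-bis(benzyloxy)-5-bromobenzene
Product: 24 (4S)-11-[3,5-bis(benzyloxy)phenyl]undecan-4-ol, via B-alkyl-9-BBN borane 23 (not isolated)
Conditions: 20, 9-BBN (2.2 equiv), THF, 0 °C → rt; then 22, Pd(dppf)Cl2 (5 mol %), 3 M aq NaOH, THF, 60 °C
Reagents that add atoms: none
Why: Terminal hydroboration followed by B-alkyl Suzuki–Miyaura coupling forms the aryl–CH2 bond without a hydrogenation that would endanger the benzyl ethers; the excess 9-BBN covers any transient O-borylation of the free hydroxyl, which the aqueous base reverses.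

Step 11
Reactants: 16 6-[(9R)-9-(tert-butyldimethylsilyloxy)dodecyl]-2,4-dimethoxybenzoic acid; 24 (4S)-11-[3,5-bis(benzyloxy)phenyl]undecan-4-ol
Product: 25 (4R)-11-[3,5-bis(benzyloxy)phenyl]undecan-4-yl 6-[(9R)-9-(tert-butyldimethylsilyloxy)dodecyl]-2,4-dimethoxybenzoate
Conditions: PPh3, DIAD, toluene, 0 °C → rt
Reagents that add atoms: none
Why: Mitsunobu esterification activates the alcohol rather than the hindered di-ortho-substituted acid, and SN2 displacement by the carboxylate inverts the carbinol from (S) to the required (R).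

Step 12
Reactants: 25 (4R)-11-[3,5-bis(benzyloxy)phenyl]undecan-4-yl 6-[(9R)-9-(tert-butyldimethylsilyloxy)dodecyl]-2,4-dimethoxybenzoate
Product: 26 (4R)-11-[3,5-bis(benzyloxy)phenyl]undecan-4-yl 6-[(9R)-9-hydroxydodecyl]-2,4-dimethoxybenzoate
Conditions: HF·pyridine, THF/pyridine, 0 °C → rt
Reagents that add atoms: none
Why: Fluoride-mediated desilylation cleaves only the Si–O bond, so the hindered benzoate, the benzyl ethers and the carbinol configuration are unaffected.

Step 13
Reactants: 26 (4R)-11-[3,5-bis(benzyloxy)phenyl]undecan-4-yl 6-[(9R)-9-hydroxydodecyl]-2,4-dimethoxybenzoate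
Product: 27 (4R)-11-[3,5-bis(benzyloxy)phenyl]undecan-4-yl 6-[(9R)-9-acetoxydodecyl]-2,4-dimethoxybenzoate
Conditions: Ac2O, pyridine, DMAP (cat.), CH2Cl2, rt
Reagents that add atoms: acetic anhydride, CC(=O)OC(C)=O
Why: DMAP-catalysed acylation of the only free hydroxyl proceeds with retention at the (R)-carbinol, since the C–O bond is not broken.

Step 14
Reactants: 27 (4R)-11-[3,5-bis(benzyloxy)phenyl]undecan-4-yl 6-[(9R)-9-acetoxydodecyl]-2,4-dimethoxybenzoate
Product: 28 5'-methoxy-integracin A, (4R)-11-(3,5-dihydroxyphenyl)undecan-4-yl 6-[(9R)-9-acetoxydodecyl]-2-hydroxy-4-methoxybenzoate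
Conditions: BCl3 (1 M in CH2Cl2, excess), pentamethylbenzene, CH2Cl2, −78 → 0 °C; H2O quench
Reagents that add atoms: none
Why: Lewis-acid ether cleavage with BCl3 should remove both benzyl ethers (the scavenger intercepts the benzyl cations) and, through chelation to the ester carbonyl, only the C2 methyl ether of ring A, leaving the C4 methoxy group, the acetate and the secondary benzoate in place.

**Compound list**

1 | 1-bromo-3,5-dimethoxybenzene | COc1cc(Br)cc(OC)c1 | starting material
2 | 1,2-dibromo-3,5-dimethoxybenzene | COc1cc(OC)c(Br)c(Br)c1 | intermediate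
3 | (R)-2-propyloxirane | CCC[C@@H]1CO1 | starting material
4 | 7-bromohept-1-ene | C=CCCCCCBr | starting material
5 | hept-6-en-1-ylmagnesium bromide | C=CCCCCC[Mg]Br | intermediate
6 | (4R)-dodec-11-en-4-ol | CCC[C@H](CCCCCCC=C)O | intermediate
7 | tert-butyl{[(4R)-dodec-11-en-4-yl]oxy}dimethylsilane | CCC[C@H](CCCCCCC=C)O[Si](C)(C)C(C)(C)C | intermediate
8 | 9-[(9R)-9-(tert-butyldimethylsilyloxy)dodecyl]-9-borabicyclo[3.3.1]nonane | CCC[C@H](CCCCCCCCB1C2CCCC1CCC2)O[Si](C)(C)C(C)(C)C | intermediate
9 | (9R)-9-(tert-butyldimethylsilyloxy)dodecan-1-ol | CCC[C@H](CCCCCCCCO)O[Si](C)(C)C(C)(C)C | intermediate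
10 | {[(4R)-12-bromododecan-4-yl]oxy}(tert-butyl)dimethylsilane | CCC[C@H](CCCCCCCCBr)O[Si](C)(C)C(C)(C)C | intermediate
11 | [(9R)-9-(tert-butyldimethylsilyloxy)dodecyl]magnesium bromide | CCC[C@H](CCCCCCCC[Mg]Br)O[Si](C)(C)C(C)(C)C | intermediate
12 | carbon dioxide | O=C=O | starting material
13 | (2-bromo-4,6-dimethoxyphenyl)magnesium chloride | COc1cc(OC)c([Mg]Cl)c(Br)c1 | intermediate
14 | 3,5-dimethoxybenzyne (1,2-didehydro-3,5-dimethoxybenzene) | COC1=CC#CC(OC)=C1 | intermediate
15 | {2-[(9R)-9-(tert-butyldimethylsilyloxy)dodecyl]-4,6-dimethoxyphenyl}magnesium bromide | CCC[C@H](CCCCCCCCc1cc(OC)cc(OC)c1[Mg]Br)O[Si](C)(C)C(C)(C)C | intermediate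
16 | 6-[(9R)-9-(tert-butyldimethylsilyloxy)dodecyl]-2,4-dimethoxybenzoic acid | CCC[C@H](CCCCCCCCc1cc(OC)cc(OC)c1C(=O)O)O[Si](C)(C)C(C)(C)C | intermediate
17 | (S)-2-propyloxirane | CCC[C@H]1CO1 | starting material
18 | 6-bromohex-1-ene | C=CCCCCBr | starting material
19 | hex-5-en-1-ylmagnesium bromide | C=CCCCC[Mg]Br | intermediate
20 | (4S)-undec-10-en-4-ol | CCC[C@@H](CCCCCC=C)O | intermediate
21 | 5-bromobenzene-1,3-diol | Oc1cc(O)cc(Br)c1 | starting material
22 | 1,3-bis(benzyloxy)-5-bromobenzene | Brc1cc(OCc2ccccc2)cc(OCc2ccccc2)c1 | intermediate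
23 | 9-[(8S)-8-hydroxyundecyl]-9-borabicyclo[3.3.1]nonane (hydroxyl drawn free; it may be held transiently as its O-boryl ether) | CCC[C@@H](CCCCCCCB1C2CCCC1CCC2)O | intermediate
24 | (4S)-11-[3,5-bis(benzyloxy)phenyl]undecan-4-ol | CCC[C@@H](CCCCCCCc1cc(OCc2ccccc2)cc(OCc2ccccc2)c1)O | intermediate
25 | (4R)-11-[3,5-bis(benzyloxy)phenyl]undecan-4-yl 6-[(9R)-9-(tert-butyldimethylsilyloxy)dodecyl]-2,4-dimethoxybenzoate | CCC[C@H](CCCCCCCCc1cc(OC)cc(OC)c1C(=O)O[C@H](CCC)CCCCCCCc1cc(OCc2ccccc2)cc(OCc2ccccc2)c1)O[Si](C)(C)C(C)(C)C | intermediate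
26 | (4R)-11-[3,5-bis(benzyloxy)phenyl]undecan-4-yl 6-[(9R)-9-hydroxydodecyl]-2,4-dimethoxybenzoate | CCC[C@H](CCCCCCCCc1cc(OC)cc(OC)c1C(=O)O[C@H](CCC)CCCCCCCc1cc(OCc2ccccc2)cc(OCc2ccccc2)c1)O | intermediate
27 | (4R)-11-[3,5-bis(benzyloxy)phenyl]undecan-4-yl 6-[(9R)-9-acetoxydodecyl]-2,4-dimethoxybenzoate | CCC[C@H](CCCCCCCCc1cc(OC)cc(OC)c1C(=O)O[C@H](CCC)CCCCCCCc1cc(OCc2ccccc2)cc(OCc2ccccc2)c1)OC(C)=O | intermediate
28 | 5'-methoxy-integracin A, (4R)-11-(3,5-dihydroxyphenyl)undecan-4-yl 6-[(9R)-9-acetoxydodecyl]-2-hydroxy-4-methoxybenzoate | CCC[C@H](CCCCCCCCc1cc(OC)cc(O)c1C(=O)O[C@H](CCC)CCCCCCCc1cc(O)cc(O)c1)OC(C)=O | target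

**Totals**

Total step count: 14. Longest linear sequence: 10 steps (steps 2 to 7, then 11 to 14).

**Steps most likely to fail**

1. Step 7 (aryne alkylation–carboxylation). The released aryne may be captured by the arylmagnesium species present instead of the alkyl Grignard, giving biaryl coupling. The adduct may be protonated before carbon dioxide arrives. Elimination from the ortho-bromoaryl Grignard may need a temperature at which the alkyl Grignard starts to be consumed by the 2-bromopropane formed in the exchange. Fallback, a stepwise construction of the same two bonds, setting out from 7 and 1: alkene 7 is hydroborated to borane 8 and coupled with bromide 1 (Pd(dppf)Cl2, K3PO4, DMF/H2O, 60 °C, B-alkyl Suzuki–Miyaura) to give tert-butyl{[(4R)-12-(3,5-dimethoxyphenyl)dodecan-4-yl]oxy}dimethylsilane F1. Bromination with NBS in MeCN at 0 °C, directed para to a methoxy group and ortho to the alkyl chain, should give {[(4R)-12-(2-bromo-3,5-dimethoxyphenyl)dodecan-4-yl]oxy}(tert-butyl)dimethylsilane F2. Bromine–lithium exchange (n-BuLi, THF, −78 °C) and a carbon dioxide quench then return to the route at acid 16.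

2. Step 14 (global deprotection with BCl3). Cleavage of the chelated methyl ether may stay incomplete at temperatures the two esters tolerate, and benzyl cations may be transferred to the electron-rich resorcinol ring despite the scavenger. Fallback, setting out from 27, with the two deprotections separated: hydrogenolysis (H2, 10% Pd/C, EtOAc, rt) removes both benzyl ethers without any cation and gives (4R)-11-(3,5-dihydroxyphenyl)undecan-4-yl 6-[(9R)-9-acetoxydodecyl]-2,4-dimethoxybenzoate F3. BCl3 (CH2Cl2, −20 → 0 °C, extra equivalents to cover the free phenols) then cleaves only the chelated C2 methyl ether and returns to the route at target 28.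

3. Step 11 (Mitsunobu esterification). The activated secondary alcohol may eliminate, or slow attack by the hindered carboxylate may allow an acyloxyphosphonium pathway that erodes inversion. Fallback, setting out from 24 and 16: alcohol 24 is converted with MsCl and Et3N (CH2Cl2, 0 °C) into (4S)-11-[3,5-bis(benzyloxy)phenyl]undecan-4-yl methanesulfonate F4. This is displaced by the caesium carboxylate of 16 (Cs2CO3, DMF, 50 °C) in an SN2 reaction with inversion, which returns to the route at ester 25.

**Further compounds**

F1 | step 7 | tert-butyl{[(4R)-12-(3,5-dimethoxyphenyl)dodecan-4-yl]oxy}dimethylsilane | CCC[C@H](CCCCCCCCc1cc(OC)cc(OC)c1)O[Si](C)(C)C(C)(C)C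
F2 | step 7 | {[(4R)-12-(2-bromo-3,5-dimethoxyphenyl)dodecan-4-yl]oxy}(tert-butyl)dimethylsilane | CCC[C@H](CCCCCCCCc1cc(OC)cc(OC)c1Br)O[Si](C)(C)C(C)(C)C
F3 | step 14 | (4R)-11-(3,5-dihydroxyphenyl)undecan-4-yl 6-[(9R)-9-acetoxydodecyl]-2,4-dimethoxybenzoate | CCC[C@H](CCCCCCCCc1cc(OC)cc(OC)c1C(=O)O[C@H](CCC)CCCCCCCc1cc(O)cc(O)c1)OC(C)=O
F4 | step 11 | (4S)-11-[3,5-bis(benzyloxy)phenyl]undecan-4-yl methanesulfonate | CCC[C@@H](CCCCCCCc1cc(OCc2ccccc2)cc(OCc2ccccc2)c1)OS(C)(=O)=O
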